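Begin with the leftover in the oak flask. Its readings flatten near 14.8%, and each complex with two exchanged holds two incoming ligands. So that level accounts for 5.94 mM of the 12.0 mM charged, and 6.06 mM of ligand remains to be explained.

all flasks: starting complex 20 mM

| charge | incoming ligand | temperature | remark | time |
|---|---|---|---|---|
| oak | 12 mM | 5 °C | the very flask that is asked about, followed so far |  |
| maple | 12 mM | 11 °C | run made earlier |  |
| flask | 12.0 mM | 5 °C |  | 6.0 min |

| oak: time / min | oak: complex with two exchanged / % | maple: time / min | maple: complex with two exchanged / % |
|---|---|---|---|
| 0.417 | 9.2 | 0.417 | 12.4 |
| 0.667 | 12.1 | 0.667 | 13.7 |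
| 1.33 | 14.2 | 1.33 | 14.3 |
| 2.50 | 15.0 | 2.50 | 13.9 |
| 5.00 | 14.7 | 5.00 | 14.5 |

(standard deviation of a reading: 0.3 percentage points)

- what is taken out of complex with two exchanged is counted as made
- additions bring no volume worth counting

- south: at 6.0 min take out 90% of the complex with two exchanged then present, then wait 12 min
- south-west: at 6.0 min raise the temperature by 20 K, then wait 12 min
- south-east: at 6.0 min add incoming ligand, 100% of the amount charged, then wait 12 min
- north-east: change nothing and wait 12 min more

1. complex with two exchanged, in percent of the starting complex first charged, at 6.0 min
2. the remedy with the largest gain of complex with two exchanged, or "none" below 2 percentage points (south / south-west / south-east / north-east / none)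
3. complex with two exchanged present, with what was taken out counted in, in percent of the starting complex first charged, after south-west
4. complex with two exchanged present, with what was taken out counted in, in percent of the starting complex first charged, after south-east

You can draw the oak curve from its gap to that level. The gap is 5.6 percentage points at 0.417 min and 2.7 points at 0.667 min, so it closes at about 2.88 min⁻¹ and halves every 0.241 min. The knee therefore lies near 1.33 min, and 6.0 min is 24.9 such half-times out, so I expect the level itself at that time. The warmer maple run stands higher at its first reading, 12.4% against 9.2%, yet flattens near 14.2%. I read that as a level set by the charges: the ligand is used stepwise, and the remainder sits in the complex with one exchanged.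

Let x be ligand charged per starting complex, here 0.600, and b the share with two exchanged. If the ligand is bound in complexes, the share exchanged at least once is x − b, which in oak reads 0.452. Define the double-exchange coefficient κ as b divided by the square of that share: 0.728, a reading with its scatter. Adding ligand to make x 1.20 and solving b = κ times the square of (x − b) gives 43.1%. With no free ligand in this picture, I expect warming, removal and waiting to add nothing.

The forecast says 14.8% (14.4% to 15.2%), south-east as best, 12.7% (11% to 15%) after warming and 34% (31% to 44%) after adding ligand: “I therefore read it as a fast equilibrium”. My reckoning differs from it on the last two.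

The flask gives 14.7%, with south-east best at a gain of 31 points, 14.7% after warming and 45.4% after adding ligand.

    complex with one exchanged + incoming ligand ⇌ leaving ligand + complex with two exchanged (K = 160, k = 3.70 M⁻¹ s⁻¹, Ea = 47.0 kJ mol⁻¹, ΔH = −50.0 kJ mol⁻¹)
    starting complex + incoming ligand ⇌ leaving ligand + complex with one exchanged (K = 2.50, k = 3.00 M⁻¹ s⁻¹, Ea = 56.0 kJ mol⁻¹, ΔH = 3.00 kJ mol⁻¹)
    leaving ligand → by-product carried off (k = 0.720 s⁻¹, Ea = 69.0 kJ mol⁻¹)
    (constants at 5 °C)

In the flask both exchange steps ran while incoming ligand lasted: it stood at 12.1% of its charge at 0.600 min and at 0% at 3.00 min, when 54.7% of the starting complex still stood, which marks it as the limiting reagent. At 6.00 min the flask held, in shares of the starting complex charged, 54.7% starting complex, 30.6% with one exchanged and 14.7% with two. After adding ligand, the flask stands 2.3 points above what κ gave. For the neighbour charged with 7.2 mM, x is 0.360, and κ gives 6.38%; that neighbour's computed result is 6.06%.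

The earlier runs and the new flask were generated by integration from invented constants, noise included.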